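## Retrosynthetic overview

1. Target 20 ⇐ 19 (MOM removal) ⇐ 18 (radical denitration); the NO2 on the ring CH2 between the two stereocentres is a traceless activating group.
2. 18 ⇐ aryl–cyclopentyl bond by conjugate addition of the arylmagnesium from iodide 7 to nitrocyclopentene 15, anti to the isopropenyl group (gives the trans relationship).
3. 15 ⇐ 13 (dehydration) ⇐ open-chain nitro aldehyde 12 by intramolecular nitro-aldol (Henry) ring closure ⇐ nitroalkene 10 + isopropenyl (Rh-catalysed asymmetric 1,4-addition sets the isopropenyl centre) ⇐ aldehyde 8.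
4. 7 ⇐ phloroglucinol 1 by Friedel–Crafts benzoylation, MOM protection and iodination.
5. Ring order: both arenes are bought; the cyclopentane (the only ring made) is closed inside the C10 fragment before the two three-step fragments are joined.

Assumption: (R)-BINAP is written for step 5 by analogy with Rh/BINAP additions to cyclic nitroalkenes; if the first run shows the opposite sense, the mirror-image ligand is used and nothing else changes.

## Route

Step 1
Reactants: 1 phloroglucinol; 2 benzoyl chloride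
Product: 3 phenyl(2,4,6-trihydroxyphenyl)methanone
Conditions: AlCl3 (3.5 equiv), PhNO2, 70 °C; aq. HCl work-up
Reagents that add atoms: benzoyl chloride, O=C(Cl)c1ccccc1
Why: Friedel–Crafts C-acylation of the symmetric, very electron-rich triol gives the mono-ketone, which is deactivated towards a second acylation.

Step 2
Reactants: 3 phenyl(2,4,6-trihydroxyphenyl)methanone; 4 chloromethyl methyl ether
Product: 5 phenyl[2,4,6-tris(methoxymethoxy)phenyl]methanone
Conditions: NaH (3.5 equiv), MOMCl (3.5 equiv), DMF, 0 °C to rt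
Reagents that add atoms: chloromethyl methyl ether, COCCl
Why: Williamson-type O-alkylation of the three phenoxides by the hard electrophile MOMCl; NaH is needed for the two hydrogen-bonded ortho hydroxyls.

Step 3
Reactants: 5 phenyl[2,4,6-tris(methoxymethoxy)phenyl]methanone; 6 N-iodosuccinimide
Product: 7 [3-iodo-2,4,6-tris(methoxymethoxy)phenyl](phenyl)methanone
Conditions: NIS (1.05 equiv), MeCN, 0 °C to rt, dark
Reagents that add atoms: N-iodosuccinimide, O=C1CCC(=O)N1I
Why: Electrophilic aromatic iodination at one of the two equivalent free positions, each flanked by two OMOM groups; the stoichiometry limits it to the mono-iodide.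

Step 4
Reactants: 8 2,2-dimethylpent-4-enal; 9 silver nitrite
Product: 10 (E)-2,2-dimethyl-5-nitropent-4-enal
Conditions: AgNO2 (3 equiv), TEMPO (0.4 equiv), 4 Å MS, DCE, 70 °C
Reagents that add atoms: silver nitrite, [Ag+].[O-]N=O
Why: Radical nitration of the terminal alkene (NO2 radical addition, TEMPO trapping, elimination) gives the (E)-nitroalkene; the aldehyde is non-enolisable and no aldehyde oxidant is present.

Step 5
Reactants: 10 (E)-2,2-dimethyl-5-nitropent-4-enal; 11 potassium trifluoro(prop-1-en-2-yl)borate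
Product: 13 (4R)-2,2-dimethyl-5-nitro-4-(prop-1-en-2-yl)cyclopentan-1-ol, via open-chain nitro aldehyde 12 (not isolated)
Conditions: [Rh(cod)2]BF4 (3 mol%), (R)-BINAP (3.3 mol%), 11 (2 equiv), toluene/H2O 10:1, 100 °C; then DBU (0.3 equiv), THF, 0 °C to rt
Reagents that add atoms: potassium trifluoro(prop-1-en-2-yl)borate, C=C(C)[B-](F)(F)F.[K+]
Why: Rh-catalysed asymmetric conjugate addition (Hayashi–Miyaura type) puts the isopropenyl group on the ligand-selected face of the nitroalkene and sets C4 as R, after which the nitronate closes onto the neopentyl aldehyde by a 5-exo intramolecular nitro-aldol (Henry) reaction; the carbinol and nitro centres form as a mixture that step 6 removes.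

Step 6
Reactants: 13 (4R)-2,2-dimethyl-5-nitro-4-(prop-1-en-2-yl)cyclopentan-1-ol
Product: 15 (5R)-3,3-dimethyl-1-nitro-5-(prop-1-en-2-yl)cyclopent-1-ene, via nitro mesylate 14 (not isolated)
Conditions: MsCl (1.5 equiv), Et3N (3 equiv), CH2Cl2, 0 °C to rt
Reagents that add atoms: none
Why: Mesylation followed by E1cB elimination gives the conjugated nitroalkene from every diastereomer of 13; the γ-carbon is quaternary, so the double bond cannot migrate and the isopropenyl centre is untouched.

Step 7
Reactants: 7 [3-iodo-2,4,6-tris(methoxymethoxy)phenyl](phenyl)methanone; 15 (5R)-3,3-dimethyl-1-nitro-5-(prop-1-en-2-yl)cyclopent-1-ene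
Product: 18 [3-[(1R,4R)-2,2-dimethyl-5-nitro-4-(prop-1-en-2-yl)cyclopentyl]-2,4,6-tris(methoxymethoxy)phenyl](phenyl)methanone, via arylmagnesium chloride 16 (not isolated), via magnesium nitronate 17 (not isolated)
Conditions: i-PrMgCl·LiCl (1.1 equiv), THF, −20 °C; then 15, −78 to −20 °C; AcOH, −78 °C
Reagents that add atoms: none
Why: Iodine–magnesium exchange (the di-ortho-substituted diaryl ketone is too hindered to add a Grignard reagent at low temperature) followed by Michael addition of the aryl group to the nitroalkene anti to the pseudo-axial isopropenyl group on the neighbouring carbon sets C1 as R, trans to C4; the nitro-bearing carbon forms as a mixture that step 8 removes.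

Step 8
Reactants: 18 [3-[(1R,4R)-2,2-dimethyl-5-nitro-4-(prop-1-en-2-yl)cyclopentyl]-2,4,6-tris(methoxymethoxy)phenyl](phenyl)methanone
Product: 19 [3-[(1R,4R)-2,2-dimethyl-4-(prop-1-en-2-yl)cyclopentyl]-2,4,6-tris(methoxymethoxy)phenyl](phenyl)methanone
Conditions: Bu3SnH (5 equiv), AIBN (0.3 equiv, in portions), toluene, reflux
Reagents that add atoms: none
Why: Radical denitration (Ono–Tanner) replaces the secondary NO2 by H at a carbon that becomes CH2, so neither stereocentre is touched; the high tin hydride concentration outruns aryl or vinyl shifts of the intermediate radical.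

Step 9
Reactants: 19 [3-[(1R,4R)-2,2-dimethyl-4-(prop-1-en-2-yl)cyclopentyl]-2,4,6-tris(methoxymethoxy)phenyl](phenyl)methanone
Product: 20 [3-[(1R,4R)-2,2-dimethyl-4-(prop-1-en-2-yl)cyclopentyl]-2,4,6-trihydroxyphenyl](phenyl)methanone
Conditions: HCl (2 M in MeOH), 40 °C
Reagents that add atoms: none
Why: Acid-catalysed acetal cleavage of the three aryl MOM ethers with methanol; the 1,1-disubstituted alkene tolerates dilute acid, and the trans geometry prevents a phenol from cyclising onto it.

## Compound list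

1 | phloroglucinol (benzene-1,3,5-triol) | Oc1cc(O)cc(O)c1 | starting material
2 | benzoyl chloride | O=C(Cl)c1ccccc1 | starting material
3 | phenyl(2,4,6-trihydroxyphenyl)methanone | O=C(c1ccccc1)c1c(O)cc(O)cc1O | intermediate
4 | chloromethyl methyl ether | COCCl | starting material
5 | phenyl[2,4,6-tris(methoxymethoxy)phenyl]methanone | COCOc1cc(OCOC)c(C(=O)c2ccccc2)c(OCOC)c1 | intermediate
6 | N-iodosuccinimide | O=C1CCC(=O)N1I | starting material
7 | [3-iodo-2,4,6-tris(methoxymethoxy)phenyl](phenyl)methanone | COCOc1cc(OCOC)c(C(=O)c2ccccc2)c(OCOC)c1I | intermediate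
8 | 2,2-dimethylpent-4-enal | C=CCC(C)(C)C=O | starting material
9 | silver nitrite | [Ag+].[O-]N=O | starting material
10 | (E)-2,2-dimethyl-5-nitropent-4-enal | O=CC(C)(C)C/C=C/[N+](=O)[O-] | intermediate
11 | potassium trifluoro(prop-1-en-2-yl)borate | C=C(C)[B-](F)(F)F.[K+] | starting material
12 | (4R)-2,2,5-trimethyl-4-(nitromethyl)hex-5-enal | C=C(C)[C@H](C[N+](=O)[O-])CC(C)(C)C=O | intermediate
13 | (4R)-2,2-dimethyl-5-nitro-4-(prop-1-en-2-yl)cyclopentan-1-ol (mixture of epimers at C1 and C5) | C=C(C)[C@@H]1C([N+](=O)[O-])C(O)C(C)(C)C1 | intermediate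
14 | (4R)-2,2-dimethyl-5-nitro-4-(prop-1-en-2-yl)cyclopentyl methanesulfonate (mixture of epimers at C1 and C5) | C=C(C)[C@@H]1C([N+](=O)[O-])C(OS(C)(=O)=O)C(C)(C)C1 | intermediate
15 | (5R)-3,3-dimethyl-1-nitro-5-(prop-1-en-2-yl)cyclopent-1-ene | C=C(C)[C@@H]1C([N+](=O)[O-])=CC(C)(C)C1 | intermediate
16 | [3-benzoyl-2,4,6-tris(methoxymethoxy)phenyl]magnesium chloride (LiCl complex) | Cl[Mg]c1c(OCOC)cc(OCOC)c(C(=O)c2ccccc2)c1OCOC | intermediate
17 | chloromagnesium nitronate of 18 (aryl on C1 R, isopropenyl on C4 R, trans) | C=C(C)[C@@H]1C(=[N+]([O-])O[Mg]Cl)[C@@H](c2c(OCOC)cc(OCOC)c(C(=O)c3ccccc3)c2OCOC)C(C)(C)C1 | intermediate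
18 | [3-[(1R,4R)-2,2-dimethyl-5-nitro-4-(prop-1-en-2-yl)cyclopentyl]-2,4,6-tris(methoxymethoxy)phenyl](phenyl)methanone (epimers at C5) | C=C(C)[C@@H]1C([N+](=O)[O-])[C@@H](c2c(OCOC)cc(OCOC)c(C(=O)c3ccccc3)c2OCOC)C(C)(C)C1 | intermediate
19 | [3-[(1R,4R)-2,2-dimethyl-4-(prop-1-en-2-yl)cyclopentyl]-2,4,6-tris(methoxymethoxy)phenyl](phenyl)methanone | C=C(C)[C@@H]1C[C@@H](c2c(OCOC)cc(OCOC)c(C(=O)c3ccccc3)c2OCOC)C(C)(C)C1 | intermediate
20 | [3-[(1R,4R)-2,2-dimethyl-4-(prop-1-en-2-yl)cyclopentyl]-2,4,6-trihydroxyphenyl](phenyl)methanone | C=C(C)[C@@H]1C[C@@H](c2c(O)cc(O)c(C(=O)c3ccccc3)c2O)C(C)(C)C1 | target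

## Step count and risks

Total step count: 9 (aryl fragment: steps 1–3; C10 fragment: steps 4–6; union and endgame: steps 7–9).
Longest linear sequence: 6 steps (1, 2, 3, 7, 8, 9 from phloroglucinol; equally 4, 5, 6, 7, 8, 9 from 2,2-dimethylpent-4-enal).

The three steps most likely to fail:

Step 5 (asymmetric alkenyl addition to an acyclic nitroalkene carrying a free aldehyde). Alkenyl additions to open-chain alkyl nitroalkenes have far less precedent than additions to cyclic enones, and the ee may be low. The fallback sets the stereocentre on a cyclic enone and brings the nitro group in afterwards; it sets out from 8 and comes back at 13. Addition of MeMgBr to 8 gives 3,3-dimethylhex-5-en-2-ol F1, and Dess–Martin oxidation gives 3,3-dimethylhex-5-en-2-one F2. Ozonolysis (O3, then Me2S) gives 3,3-dimethyl-4-oxopentanal F3, which aqueous KOH closes by intramolecular aldol condensation to 5,5-dimethylcyclopent-2-en-1-one F4. Rh/(S)-BINAP addition of 11 to this enone gives (4S)-2,2-dimethyl-4-(prop-1-en-2-yl)cyclopentan-1-one F5. Nitration at its only enolisable position (KOt-Bu, isoamyl nitrate, THF, −40 °C) gives (4R)-2,2-dimethyl-5-nitro-4-(prop-1-en-2-yl)cyclopentan-1-one F6, and NaBH4 reduction gives 13.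

Step 7 (hindered union with a ketone-bearing Grignard reagent). The β-carbon of 15 sits next to a quaternary centre, and 16 carries two ortho substituents and a ketone. The fallback uses a more nucleophilic, ketone-free aryllithium and moves the benzoylation to the end; it sets out from 1 and 15 and comes back at 19. NaH/MOMCl converts 1 into 1,3,5-tris(methoxymethoxy)benzene F7. Its aryllithium (n-BuLi, THF, 0 °C) adds to 15 at −78 °C to give 2-[(1R,4R)-2,2-dimethyl-5-nitro-4-(prop-1-en-2-yl)cyclopentyl]-1,3,5-tris(methoxymethoxy)benzene F8. Bu3SnH/AIBN denitration gives 2-[(1R,4R)-2,2-dimethyl-4-(prop-1-en-2-yl)cyclopentyl]-1,3,5-tris(methoxymethoxy)benzene F9. Directed ortho-lithiation between two OMOM groups (n-BuLi, TMEDA) and acylation with N-methoxy-N-methylbenzamide then gives 19.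

Step 8 (tin hydride denitration of an unactivated secondary nitro group next to a benzophenone). The reaction may be sluggish or may touch the ketone. The fallback replaces the radical step by reduction and deamination; it sets out from 18 and comes back at 19. Zn dust in AcOH/THF reduces the nitro group to give [3-[(1R,4R)-5-amino-2,2-dimethyl-4-(prop-1-en-2-yl)cyclopentyl]-2,4,6-tris(methoxymethoxy)phenyl](phenyl)methanone F10. Direct deamination of this primary amine with an anomeric amide reagent (N-(benzyloxy)-N-(pivaloyloxy)-4-(trifluoromethyl)benzamide, MeCN, 45 °C) then gives 19.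

## Further compounds

F1 | step 5 | 3,3-dimethylhex-5-en-2-ol | C=CCC(C)(C)C(C)O
F2 | step 5 | 3,3-dimethylhex-5-en-2-one | C=CCC(C)(C)C(C)=O
F3 | step 5 | 3,3-dimethyl-4-oxopentanal | CC(=O)C(C)(C)CC=O
F4 | step 5 | 5,5-dimethylcyclopent-2-en-1-one | O=C1C=CCC1(C)C
F5 | step 5 | (4S)-2,2-dimethyl-4-(prop-1-en-2-yl)cyclopentan-1-one | C=C(C)[C@@H]1CC(=O)C(C)(C)C1
F6 | step 5 | (4R)-2,2-dimethyl-5-nitro-4-(prop-1-en-2-yl)cyclopentan-1-one | C=C(C)[C@@H]1C([N+](=O)[O-])C(=O)C(C)(C)C1
F7 | step 7 | 1,3,5-tris(methoxymethoxy)benzene | COCOc1cc(OCOC)cc(OCOC)c1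
F8 | step 7 | 2-[(1R,4R)-2,2-dimethyl-5-nitro-4-(prop-1-en-2-yl)cyclopentyl]-1,3,5-tris(methoxymethoxy)benzene | C=C(C)[C@@H]1C([N+](=O)[O-])[C@@H](c2c(OCOC)cc(OCOC)cc2OCOC)C(C)(C)C1
F9 | step 7 | 2-[(1R,4R)-2,2-dimethyl-4-(prop-1-en-2-yl)cyclopentyl]-1,3,5-tris(methoxymethoxy)benzene | C=C(C)[C@@H]1C[C@@H](c2c(OCOC)cc(OCOC)cc2OCOC)C(C)(C)C1
F10 | step 8 | [3-[(1R,4R)-5-amino-2,2-dimethyl-4-(prop-1-en-2-yl)cyclopentyl]-2,4,6-tris(methoxymethoxy)phenyl](phenyl)methanone | C=C(C)[C@@H]1C(N)[C@@H](c2c(OCOC)cc(OCOC)c(C(=O)c3ccccc3)c2OCOC)C(C)(C)C1
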